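**Retrosynthetic overview**
- Target 14 is unmasked from its C5 triisopropylsilyl ether 13, which comes from phenol-alcohol 12 by acetylating the C2-OH and the C2'-OH together.
- The strategy rests on ring carbons C1 (bearing side-chain carbon C1') and C2 (bearing the acetoxy oxygen) being neighbours, with C2 next to the methoxy-bearing C3. The C1-C1' and C2-O bonds are therefore cut together, back to an aryne spanning C1/C2.
- Aryne 9 is released from chloroarene 2 (silylated 3-chloro-5-methoxyphenol 1). The carbon partner is the beta-oxido alkyllithium 7 from chlorohydrin 6, and the C2 oxygen comes from borylation and peroxide oxidation of the C2-Li bond.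
- Chlorohydrin 6 and its stereocentre C2' (R) come from dodecyl Grignard opening of (R)-epichlorohydrin 4.
- No ring is formed at any stage; the benzene ring is bought with the C3 and C5 oxygens in place.

Key step: step 3

Remark: 3-chloro-5-methoxyphenol, 1-bromododecane and (R)-epichlorohydrin are taken as purchasable; ring atoms are numbered C1 (side chain), C2 (OAc), C3 (OMe), C5 (OH), and side-chain atoms C1' (benzylic) and C2' (stereocentre, R in the target).

Step 1
Reactants: 1 3-chloro-5-methoxyphenol
Product: 2 1-chloro-3-methoxy-5-(triisopropylsilyloxy)benzene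
Conditions: TIPSCl, imidazole, DMF, rt
Reagents that add atoms: triisopropylsilyl chloride, CC(C)[Si](Cl)(C(C)C)C(C)C
Why: Imidazole-promoted silylation of a phenol (silyl ether formation via the N-silylimidazolium) should be clean, and the bulky triisopropylsilyl ether withstands the organolithium reagents of step 3 while shielding its own ortho positions from lithiation.

Step 2
Reactants: 3 1-bromododecane; 4 (R)-epichlorohydrin
Product: 6 (R)-1-chloropentadecan-2-ol, via dodecylmagnesium bromide 5 (not isolated)
Conditions: Mg, THF, 40 °C; then CuI (10 mol %), 4, THF, −40 → −20 °C; then 1 M HCl, 0 °C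
Reagents that add atoms: none
Why: The Grignard reagent 5, turned into a dodecylcuprate by catalytic CuI, opens the epoxide at its unsubstituted CH2 carbon (copper-catalysed Grignard epoxide opening) faster than it displaces chloride, and at −40 °C the magnesium alkoxide does not close to a new epoxide, so the stereocentre of 4, which is not a reacting centre, is carried over unchanged as (R).

Step 3
Reactants: 2 1-chloro-3-methoxy-5-(triisopropylsilyloxy)benzene; 6 (R)-1-chloropentadecan-2-ol
Product: 12 (R)-1-[2-hydroxy-3-methoxy-5-(triisopropylsilyloxy)phenyl]pentadecan-2-ol, via lithium (S)-1-lithiopentadecan-2-olate 7 (not isolated), via 2-lithio chloroarene 8 (not isolated), via 3-methoxy-5-(triisopropylsilyloxy)benzyne 9 (not isolated), via C2-lithiated adduct 10 (not isolated), via lithium aryltrimethoxyborate 11 (not isolated)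
Conditions: (a) 6 (1.5 equiv), n-BuLi, THF, −78 °C, then lithium naphthalenide (LiC10H8, 2 equiv per C-Cl), −78 °C; (b) separately 2, s-BuLi (1.0 equiv), THF, −78 °C; (c) solution b into a at −78 °C, then slowly to −50 °C; (d) B(OMe)3, −78 °C → rt; (e) AcOH, 30% H2O2, 0 °C → rt
Reagents that add atoms: hydrogen peroxide, OO
Why: Proposed new method: s-BuLi removes the ring hydrogen flanked by chlorine and methoxy (the most acidic site, the silyloxy group being too bulky to direct), and on warming the 2-lithio chloroarene 8 loses LiCl to give aryne 9 across C1 and C2, to which the primary carbanion of 7 adds at C1, the aryne carbon remote from the methoxy group, because the inductively withdrawing methoxy distorts the aryne and stabilises negative charge at C2, leaving lithium at C2 chelated by the methoxy oxygen in 10. B(OMe)3 turns this C-Li bond into borate 11, and H2O2 in AcOH triggers the aryl shift from boron to oxygen that gives the C2 phenol. The closest known reaction type is the addition of simple alkyllithiums to 3-methoxybenzynes released from ortho-lithiated haloanisoles with electrophilic trapping of the new aryllithium, and beta-oxido alkyllithiums made from chlorohydrins by deprotonation and reductive lithiation are known reagents; their use as the aryne partner is the untested element. No ring is closed and no stereocentre is created, since C2' is carried in from 6 and takes part in no bond change (7 reads S only because CH2Li ranks below the alkyl chain). The selectivity needed is regiochemical (carbon at C1, oxygen at C2) and is secured by the C3 methoxy group, while chemoselectivity rests on an amine-free base (a lithium amide would leave an N-H that quenches 7 and 10) and on aryne release near −50 °C, cold enough for 7 to outlast beta-elimination of Li2O.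

Step 4
Reactants: 12 (R)-1-[2-hydroxy-3-methoxy-5-(triisopropylsilyloxy)phenyl]pentadecan-2-ol
Product: 13 (R)-1-[2-acetoxy-3-methoxy-5-(triisopropylsilyloxy)phenyl]pentadecan-2-yl acetate
Conditions: Ac2O, pyridine, DMAP (cat.), CH2Cl2, 0 °C → rt
Reagents that add atoms: acetic anhydride, CC(=O)OC(C)=O
Why: DMAP-catalysed acylation (nucleophilic catalysis via the N-acetylpyridinium) should esterify the hindered C2 phenol and the secondary C2' alcohol in one operation, with the C5 oxygen masked as its silyl ether and no bond to the stereocentre broken.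

Step 5
Reactants: 13 (R)-1-[2-acetoxy-3-methoxy-5-(triisopropylsilyloxy)phenyl]pentadecan-2-yl acetate
Product: 14 (R)-1-(2-acetoxy-5-hydroxy-3-methoxyphenyl)pentadecan-2-yl acetate (CNP0236046.1)
Conditions: Bu4NF, AcOH, THF, 0 °C
Reagents that add atoms: none
Why: Fluoride cleaves the aryl O-Si bond (desilylation driven by Si-F bond formation), and the AcOH buffer protonates the C5 phenoxide as it forms so that neither acetate is cleaved or transferred.

**Compound list**
1 | 3-chloro-5-methoxyphenol | COc1cc(O)cc(Cl)c1 | starting material
2 | 1-chloro-3-methoxy-5-(triisopropylsilyloxy)benzene | COc1cc(Cl)cc(O[Si](C(C)C)(C(C)C)C(C)C)c1 | intermediate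
3 | 1-bromododecane | CCCCCCCCCCCCBr | starting material
4 | (R)-epichlorohydrin | ClC[C@H]1CO1 | starting material
5 | dodecylmagnesium bromide (not isolated) | CCCCCCCCCCCC[Mg]Br | intermediate
6 | (R)-1-chloropentadecan-2-ol | CCCCCCCCCCCCC[C@H](CCl)O | intermediate
7 | lithium (S)-1-lithiopentadecan-2-olate (not isolated; same spatial arrangement as 6) | CCCCCCCCCCCCC[C@H](C[Li])O[Li] | intermediate
8 | [2-chloro-6-methoxy-4-(triisopropylsilyloxy)phenyl]lithium (2-lithio chloroarene, not isolated) | COc1cc(O[Si](C(C)C)(C(C)C)C(C)C)cc(Cl)c1[Li] | intermediate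
9 | 3-methoxy-5-(triisopropylsilyloxy)benzyne (aryne across C1/C2, not isolated) | COC1=CC(O[Si](C(C)C)(C(C)C)C(C)C)=CC#C1 | intermediate
10 | lithium (R)-1-[2-lithio-3-methoxy-5-(triisopropylsilyloxy)phenyl]pentadecan-2-olate (C2-lithiated adduct, not isolated) | CCCCCCCCCCCCC[C@H](Cc1cc(O[Si](C(C)C)(C(C)C)C(C)C)cc(OC)c1[Li])O[Li] | intermediate
11 | dilithium (R)-1-[3-methoxy-2-(trimethoxyboranuidyl)-5-(triisopropylsilyloxy)phenyl]pentadecan-2-olate (lithium aryltrimethoxyborate, not isolated) | [Li+].[Li+].CCCCCCCCCCCCC[C@H](Cc1cc(O[Si](C(C)C)(C(C)C)C(C)C)cc(OC)c1[B-](OC)(OC)OC)[O-] | intermediate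
12 | (R)-1-[2-hydroxy-3-methoxy-5-(triisopropylsilyloxy)phenyl]pentadecan-2-ol | CCCCCCCCCCCCC[C@H](Cc1cc(O[Si](C(C)C)(C(C)C)C(C)C)cc(OC)c1O)O | intermediate
13 | (R)-1-[2-acetoxy-3-methoxy-5-(triisopropylsilyloxy)phenyl]pentadecan-2-yl acetate | CCCCCCCCCCCCC[C@H](Cc1cc(O[Si](C(C)C)(C(C)C)C(C)C)cc(OC)c1OC(C)=O)OC(C)=O | intermediate
14 | (R)-1-(2-acetoxy-5-hydroxy-3-methoxyphenyl)pentadecan-2-yl acetate (CNP0236046.1) | CCCCCCCCCCCCC[C@H](Cc1cc(O)cc(OC)c1OC(C)=O)OC(C)=O | target

**Step count**
Total steps: 5. Longest linear sequence: 4 steps (1 → 2 → 12 → 13 → 14, or 3/4 → 6 → 12 → 13 → 14).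

**Steps most likely to fail**

1. Step 3 (proposed new method). The alkyllithium may be lost by beta-elimination of lithium oxide before LiCl loss from the lithiated chloroarene sets in. The aryne would then be consumed by aryllithium species instead of the chain nucleophile. Incomplete or misdirected lithiation would add to the loss. The fallback uses only known chemistry; it sets out from 6 and comes back at 12, with the C2 oxygen bought in place and the C1-C1' bond made by aryllithium opening of an epoxide. Chlorohydrin 6 is closed with aqueous NaOH to (R)-2-tridecyloxirane F1, the stereocentre being untouched because its oxygen is the nucleophile. The arene comes from purchased 5-bromovanillin F2, whose bromine, hydroxyl, methoxy and formyl groups sit on the carbons that become C1, C2, C3 and C5. Benzylation (BnBr, K2CO3, DMF) should give 4-(benzyloxy)-3-bromo-5-methoxybenzaldehyde F3. Baeyer-Villiger oxidation with mCPBA in CH2Cl2 should give 4-(benzyloxy)-3-bromo-5-methoxyphenyl formate F4, and K2CO3 in MeOH should release 4-(benzyloxy)-3-bromo-5-methoxyphenol F5. Silylation (TIPSCl, imidazole) should give [4-(benzyloxy)-3-bromo-5-methoxyphenoxy]triisopropylsilane F6. Bromine-lithium exchange with n-BuLi in THF at −78 °C should give [2-(benzyloxy)-3-methoxy-5-(triisopropylsilyloxy)phenyl]lithium F7. With BF3·OEt2 at −78 °C this should open F1 at its terminal CH2 to (R)-1-[2-(benzyloxy)-3-methoxy-5-(triisopropylsilyloxy)phenyl]pentadecan-2-ol F8. Hydrogenolysis (H2, Pd/C, EtOAc) then frees the C2 phenol and rejoins the route at 12.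

2. Step 5. The C5 phenoxide or basic fluoride may cleave the C2 aryl acetate or transfer its acetyl group between molecules during desilylation. The fallback sets out from 12 and comes back at 14, relying on steric differentiation of the two aryl esters. Bu4NF in THF at 0 °C under argon should give (R)-1-(2,5-dihydroxy-3-methoxyphenyl)pentadecan-2-ol F9, which is acetylated at once (Ac2O, pyridine, DMAP) to (R)-1-(2,5-diacetoxy-3-methoxyphenyl)pentadecan-2-yl acetate F10. NH4OAc in MeOH at rt is a reagent that cleaves aryl acetates while sparing alkyl acetates. It should remove the unhindered C5 acetate, flanked by two ring hydrogens, in preference to the C2 acetate, flanked by methoxy and the side chain, to give 14.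

3. Step 2. The organometallic may attack the C-Cl carbon, or the product alkoxide may close to a new epoxide that takes up a second equivalent of Grignard reagent; either would lower the yield and could erode configurational purity. The fallback sets out from 4 and comes back at 6, replacing the cuprate opening by a Lewis-acid-mediated alkynylation that cannot close the epoxide. Purchased 1-dodecyne F11 is deprotonated with n-BuLi in THF at −78 °C to dodec-1-ynyllithium F12. With BF3·OEt2 this should open 4 at the epoxide CH2 at −78 °C to (R)-1-chloropentadec-4-yn-2-ol F13. Hydrogenation (H2, Pd/C, EtOAc) should then saturate the triple bond to give 6.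

**Further compounds**
F1 | step 3 | (R)-2-tridecyloxirane | CCCCCCCCCCCCC[C@@H]1CO1
F2 | step 3 | 5-bromovanillin (3-bromo-4-hydroxy-5-methoxybenzaldehyde, purchased) | COc1cc(C=O)cc(Br)c1O
F3 | step 3 | 4-(benzyloxy)-3-bromo-5-methoxybenzaldehyde | COc1cc(C=O)cc(Br)c1OCc1ccccc1
F4 | step 3 | 4-(benzyloxy)-3-bromo-5-methoxyphenyl formate | COc1cc(OC=O)cc(Br)c1OCc1ccccc1
F5 | step 3 | 4-(benzyloxy)-3-bromo-5-methoxyphenol | COc1cc(O)cc(Br)c1OCc1ccccc1
F6 | step 3 | [4-(benzyloxy)-3-bromo-5-methoxyphenoxy]triisopropylsilane | COc1cc(O[Si](C(C)C)(C(C)C)C(C)C)cc(Br)c1OCc1ccccc1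
F7 | step 3 | [2-(benzyloxy)-3-methoxy-5-(triisopropylsilyloxy)phenyl]lithium | COc1cc(O[Si](C(C)C)(C(C)C)C(C)C)cc([Li])c1OCc1ccccc1
F8 | step 3 | (R)-1-[2-(benzyloxy)-3-methoxy-5-(triisopropylsilyloxy)phenyl]pentadecan-2-ol | CCCCCCCCCCCCC[C@H](Cc1cc(O[Si](C(C)C)(C(C)C)C(C)C)cc(OC)c1OCc1ccccc1)O
F9 | step 5 | (R)-1-(2,5-dihydroxy-3-methoxyphenyl)pentadecan-2-ol | CCCCCCCCCCCCC[C@H](Cc1cc(O)cc(OC)c1O)O
F10 | step 5 | (R)-1-(2,5-diacetoxy-3-methoxyphenyl)pentadecan-2-yl acetate | CCCCCCCCCCCCC[C@H](Cc1cc(OC(C)=O)cc(OC)c1OC(C)=O)OC(C)=O
F11 | step 2 | 1-dodecyne (purchased) | CCCCCCCCCCC#C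
F12 | step 2 | dodec-1-ynyllithium | CCCCCCCCCCC#C[Li]
F13 | step 2 | (R)-1-chloropentadec-4-yn-2-ol | CCCCCCCCCCC#CC[C@H](CCl)O
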